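## Structural features

- The target is a 6/6/9/4 tetracycle. A diformylphloroglucinol ring is joined through an ether oxygen and the benzylic carbon C1′ to form a dihydropyran, and that chroman is trans-fused across C4–C5 to a nine-membered carbocycle (caryophyllane numbering).
- The nine-membered ring is in turn trans-fused at C1/C9 to a gem-dimethylcyclobutane and carries an exocyclic methylene at C8.
- Three stereocentres are contiguous: C1′ (phenyl-bearing diarylmethine), C5 (methine) and C4 (quaternary, bearing the aryl ether oxygen and the C12 methyl). The pair C1/C9 is insulated from them by C2–C3 on one side and C6–C8 on the other.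
- Fragile groups are the two salicylaldehyde-type formyl groups, the electron-rich free phenols, the tertiary alkyl aryl ether at C4 (prone to acid ionisation), the acid-sensitive 1,1-disubstituted alkene, and C9, which is epimerisable whenever C8 is a carbonyl.
- The real difficulties are the nine-membered ring, the tertiary aryl ether that cannot be made by substitution, and the relay of configuration between the remote C1/C9 pair and the C4/C5 pair.
- The key step exploits the substitution of C4: it carries an oxygen, a carbon that can be a carboxyl (C12), and a bond to C5. C4–C5 is therefore the bond made when an α-aryloxy ester enolate undergoes a [3,3] shift onto an allylic ester whose far alkene carbon is C5.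
- Embedding that array in a thirteen-membered lactone makes the shift a ring contraction: it closes the nine-membered carbocycle and leaves on C5 a vinyl group whose inner carbon is the future C1′.

## Logic of the disconnections

39 is cut at the two aryl–CHO bonds to give 37. The formyl groups are incompatible with ylides, hydrides and Grignard reagents, so they go on last. The demand on the forward step is an electrophile that attacks the trioxygenated ring at both free positions and leaves the C8 methylene alone.

37 is cut at C8=C15 and at the two phenol O–H bonds to give 35 through 36. A ketone at C8 makes C9 correctable. The phenol oxygens are carried as benzyl ethers and not as methyl ethers, so that they come off by neutral hydrogenolysis; a boron trihalide would threaten the tertiary C4–O bond. The demand is that the benzyl groups are removed before the alkene exists.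

35 is cut at the aryl–C1′ bond and at the C1′–phenyl bond to give 31 and 32 through 33. This removes one ring and one stereocentre and reduces the chroman to an aryl ether. The forward cationic closure must place the phenyl group trans to the C12 methyl and must not ionise the C4–O bond.

31 is traced to 26 through 29, 28 and 27 by adding back one carbon at C1′ (a vinyl group) and raising C12 from methyl to carboxyl. These are exactly the two groups a Claisen shift leaves on the new bond. The forward demands are a hydride displacement at a neopentyl-type carbon and an alkene cleavage that spares the electron-rich arene.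

26 is cut at C4–C5 with re-formation of the allylic C–O bond to give 23. The medium ring is exchanged for an easily closed macrolactone and the quaternary ether carbon for a methine whose configuration does not matter. The forward step must control C4 relative to C5 through the enolate and alkene geometries, and both relative to C1/C9 through the ring.

23 is cut at the lactone C–O bond to give 21, and 21 at the C5=C1′ double bond (through 20 and 19) to give 17 and 18. The result is an open chain with a terminal alkene. The forward demands are an E-selective alkene construction and a high-dilution lactonisation.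

17 is cut at C7–C8 (through 16 and 15) to give 12 and 13, with C9 returned to the cis configuration of its precursor. This leaves a cyclobutane acid with one side chain. The forward acylation must spare the ester, and the epimerisation must invert C9 only.

12 is cut at C3–C4 (through 11) to give 7 and 10, and 10 at the O–C4 bond to give 8 and 9. The ether is made on an unhindered carbon. The demand is only an olefination that tolerates a free carboxylate.

7 is cut back through 5 and 4 to 3 by re-forming the C8–C3 bond of a cyclopentanone, and 3 is cut at C1–C11 and C9–C10 to give 1 and 2. The cleavage is placed at the enol ether bond and not across the enone double bond. Only then does the aldehyde carbon become C3, and only then does a two-carbon olefination reach C4; a formyl group directly on the cyclobutane would give a chain one carbon short. The forward photocycloaddition must be head-to-tail and anti to the silyloxy group.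

## Other disconnections considered

Alternative 1: The cut removes C1–C9 and C10–C11 together, opening both the cyclobutane and the nine-membered ring to the enyne A1, a finished chroman with a prenyl-type alkene (C1=C11) and a terminal alkyne (C9≡C10).
- Forward step: cationic monovalent gold, [Au(NCMe){P(t-Bu)2(biphenyl-2-yl)}]SbF6, activates the alkyne. C1 attacks C9 and the vinylgold carbon C10 closes on the C11 cation to give the cyclobutene A2.
- In favour: two rings and two C–C bonds form in one operation, no cyclobutane building block is needed, and C4, C5 and C1′ are made beforehand on a simple chroman. On step economy this is better than the chosen plan.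
- Against: a nine-membered ring is small for a macrocyclic enyne [2+2], so oligomerisation and skeletal rearrangement compete. The dimethoxyarene is itself a nucleophile towards a gold-activated alkyne. C1 is created in the ring-forming step under control only from centres five or more atoms away or from the sacrificial C8 silyl ether. C9 is set afterwards by hydrogenating C9=C10.
- Comparison: both plans work at the edge of ring-size precedent and both can correct C9 through a C8 ketone; on these points they are equal. The chosen plan is stronger on C1, which it fixes in the first step next to a directing group.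

Alternative 2: The cut is C2=C3, leading back to the diene A3, a 2-methyl-2-vinylchroman tethered to a trans-2-vinylcyclobutyl ketone.
- Forward step: second-generation Grubbs catalyst joins the two vinyl groups to the Z-cyclononene A4.
- In favour: all five stereocentres exist before ring closure, so the ring-forming step creates none. On stereochemical risk in the key step this is better than the chosen plan. A Z alkene suits a nine-membered ring, and the product needs only alkene hydrogenation before the common endgame.
- Against: one vinyl group sits on the fully substituted C4 beside the aryloxy group and the other on a cyclobutane carbon flanked by the gem-dimethyl group, so neither is a good site for initiation. Nine-membered rings are among the least favourable for metathesis, and dimerisation is the expected competitor. The quaternary vinyl ether with defined C4, C5 and C1′ has to be built separately, and the trans-cyclobutane fragment is needed just as in the chosen plan.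
- Comparison: step count is about equal. The chosen plan is mechanistically surer of closing the ring, because a six-membered transition state inside a macrocycle replaces an end-to-end closure.

Alternative 3: The cut is C9–C10 and C1–C11, leading back to the chroman-fused Z-cyclononenone A5 and isobutene.
- Forward step: sensitised irradiation (thioxanthone) forms the cyclobutane and gives the ketone A6.
- In favour: the reagent is trivial, the head-to-tail orientation puts C11 on the β-carbon C1 as required, no chiral cyclobutane synthon is needed, and A6 is the methyl-ether counterpart of 35. For the cyclobutane this is better in step economy. C9 is correctable by base in both plans, an equal point.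
- Against: the nine-membered ring of A5 still has to be made, so the hardest problem is moved and not solved. The face of addition at C1 depends on chroman centres far away in a flexible ring. Medium-ring enones isomerise about the double bond on excitation, and head-to-head adducts are possible.
- Comparison: the chosen plan is stronger on C1 and on having a defined answer for the medium ring.

Key step: step 15

Remark on numbering and stereochemistry: caryophyllane numbering is used throughout. C4 is an epimeric mixture from 12 to 23, which is harmless because step 15 makes it trigonal. The anti, head-to-tail adduct 3 is assumed to be the main product of step 1 and to be separable from minor isomers.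

## Route

Step 1
Reactants: 1 (S)-4-(tert-butyldimethylsilyloxy)cyclopent-2-enone; 2 isobutene
Product: 3 (1R,4S,5R)-4-(tert-butyldimethylsilyloxy)-6,6-dimethylbicyclo[3.2.0]heptan-2-one
Conditions: hν (350 nm, Pyrex), excess 2, CH2Cl2, −78 °C
Reagents that add atoms: none
Why: Enone–alkene [2+2] photocycloaddition; the five-membered ring enforces a cis fusion, isobutene should add head-to-tail (CMe2 on the β-carbon, as C11 must sit next to C1) and anti to the silyloxy group, which fixes C1 as R. C9 is set cis here and corrected in step 9.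

Step 2
Reactants: 3 (1R,4S,5R)-4-(tert-butyldimethylsilyloxy)-6,6-dimethylbicyclo[3.2.0]heptan-2-one
Product: 4 (1R,5R)-6,6-dimethylbicyclo[3.2.0]hept-3-en-2-one
Conditions: DBU, CH2Cl2, 0 °C → rt
Reagents that add atoms: none
Why: E1cB β-elimination of the silanol from a β-silyloxy ketone; the ring-fusion centres are untouched and the auxiliary stereocentre has done its work.

Step 3
Reactants: 4 (1R,5R)-6,6-dimethylbicyclo[3.2.0]hept-3-en-2-one
Product: 5 triethyl{[(1R,5R)-6,6-dimethylbicyclo[3.2.0]hept-2-en-2-yl]oxy}silane
Conditions: Et3SiH, RhCl(PPh3)3 (1 mol %), THF, 50 °C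
Reagents that add atoms: triethylsilane, CC[SiH](CC)CC
Why: Rhodium-catalysed 1,4-hydrosilylation of an enone with a monohydrosilane gives the silyl enol ether regiospecifically, with the double bond between the carbonyl carbon (future C8) and its methylene neighbour (future C3), away from the ring fusion.

Step 4
Reactants: 5 triethyl{[(1R,5R)-6,6-dimethylbicyclo[3.2.0]hept-2-en-2-yl]oxy}silane
Product: 7 (1R,2R)-3,3-dimethyl-2-(2-oxoethyl)cyclobutane-1-carboxylic acid (cis), via triethylsilyl ester 6 (not isolated)
Conditions: O3, CH2Cl2, −78 °C; Me2S, −78 °C → rt; aqueous work-up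
Reagents that add atoms: ozone, [O-][O+]=O
Why: Ozonolysis of a silyl enol ether cleaves the C8–C3 bond to a carboxyl (C8) and an aldehyde (C3). C2 and C3 stay on the ring, so the next two-carbon olefination reaches C4.

Step 5
Reactants: 8 3,5-bis(benzyloxy)phenol; 9 methyl 2-diazo-2-(dimethoxyphosphoryl)acetate
Product: 10 methyl 2-[3,5-bis(benzyloxy)phenoxy]-2-(dimethoxyphosphoryl)acetate (racemic)
Conditions: Rh2(OAc)4 (1 mol %), toluene, 80 °C
Reagents that add atoms: none
Why: Rhodium-carbenoid O–H insertion of a diazophosphonoacetate into a phenol, the usual entry to α-aryloxy phosphonoacetates. It makes the C4–O bond while C4 is an unhindered methine, so no substitution at a tertiary centre is ever needed.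

Step 6
Reactants: 7 (1R,2R)-3,3-dimethyl-2-(2-oxoethyl)cyclobutane-1-carboxylic acid; 10 methyl 2-[3,5-bis(benzyloxy)phenoxy]-2-(dimethoxyphosphoryl)acetate
Product: 11 (1R,2R)-2-{3-[3,5-bis(benzyloxy)phenoxy]-4-methoxy-4-oxobut-2-en-1-yl}-3,3-dimethylcyclobutane-1-carboxylic acid (E/Z mixture)
Conditions: NaH (2.2 equiv), THF, 0 °C → rt; then dilute HCl
Reagents that add atoms: none
Why: Horner–Wadsworth–Emmons olefination of the aldehyde (the carboxylate is a spectator) forms C3=C4 and brings in C4, C12 and the aryloxy group. The alkene geometry is irrelevant because the double bond is reduced next.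

Step 7
Reactants: 11 (1R,2R)-2-{3-[3,5-bis(benzyloxy)phenoxy]-4-methoxy-4-oxobut-2-en-1-yl}-3,3-dimethylcyclobutane-1-carboxylic acid
Product: 12 (1R,2R)-2-{3-[3,5-bis(benzyloxy)phenoxy]-4-methoxy-4-oxobutyl}-3,3-dimethylcyclobutane-1-carboxylic acid (both C4 epimers)
Conditions: Mg turnings, MeOH, 0 °C → rt; then dilute HCl
Reagents that add atoms: none
Why: Dissolving-metal conjugate reduction of the α-aryloxy acrylate with magnesium in methanol saturates C3–C4 without hydrogenolysing the benzyl ethers. C4 forms as both epimers, which is immaterial.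

Step 8
Reactants: 12 (1R,2R)-2-{3-[3,5-bis(benzyloxy)phenoxy]-4-methoxy-4-oxobutyl}-3,3-dimethylcyclobutane-1-carboxylic acid; 13 but-3-en-1-ylzinc bromide
Product: 15 methyl 2-[3,5-bis(benzyloxy)phenoxy]-4-[(1R,4R)-2,2-dimethyl-4-(pent-4-enoyl)cyclobutyl]butanoate (cis), via acid chloride 14 (not isolated)
Conditions: 1-chloro-N,N,2-trimethylprop-1-en-1-amine, CH2Cl2, 0 °C → rt; then 13, Pd(PPh3)4 (5 mol %), THF, 0 °C → rt
Reagents that add atoms: none
Why: The acid becomes its chloride under neutral conditions and is coupled with the alkylzinc halide under palladium catalysis (Negishi acylation). This forms C7–C8 and tolerates the methyl ester and the aryl ethers.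

Step 9
Reactants: 15 methyl 2-[3,5-bis(benzyloxy)phenoxy]-4-[(1R,4R)-2,2-dimethyl-4-(pent-4-enoyl)cyclobutyl]butanoate
Product: 16 methyl 2-[3,5-bis(benzyloxy)phenoxy]-4-[(1R,4S)-2,2-dimethyl-4-(pent-4-enoyl)cyclobutyl]butanoate (trans)
Conditions: NaOMe (0.3 equiv), MeOH, rt
Reagents that add atoms: none
Why: Base-mediated epimerisation α to the ketone moves C9 to the thermodynamically preferred trans-1,2-disubstituted cyclobutane (C9 becomes S), while C1 has no acidifying group and keeps its configuration. A Claisen-type closure from C9 onto the ester is disfavoured because its product would be a non-enolisable β-dicarbonyl.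

Step 10
Reactants: 16 methyl 2-[3,5-bis(benzyloxy)phenoxy]-4-[(1R,4S)-2,2-dimethyl-4-(pent-4-enoyl)cyclobutyl]butanoate
Product: 17 methyl 2-[3,5-bis(benzyloxy)phenoxy]-4-{(1R,4S)-4-[2-(but-3-en-1-yl)-1,3-dioxolan-2-yl]-2,2-dimethylcyclobutyl}butanoate
Conditions: Me3SiOCH2CH2OSiMe3, Me3SiOTf (5 mol %), CH2Cl2, −78 → −20 °C; pyridine
Reagents that add atoms: 1,2-bis(trimethylsilyloxy)ethane, C[Si](C)(C)OCCO[Si](C)(C)C
Why: Ketalisation with the bis-silyl glycol under silyl triflate catalysis masks C8, so that it is not enolised in step 15 or attacked in steps 16, 18 and 20. It also locks the C9 configuration.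

Step 11
Reactants: 17 methyl 2-[3,5-bis(benzyloxy)phenoxy]-4-{(1R,4S)-4-[2-(but-3-en-1-yl)-1,3-dioxolan-2-yl]-2,2-dimethylcyclobutyl}butanoate; 18 (E)-but-2-enal
Product: 19 methyl 2-[3,5-bis(benzyloxy)phenoxy]-4-[(1R,4S)-2,2-dimethyl-4-{2-[(3E)-5-oxopent-3-en-1-yl]-1,3-dioxolan-2-yl}cyclobutyl]butanoate
Conditions: 18 (5 equiv), second-generation Hoveyda–Grubbs catalyst (5 mol %), CH2Cl2, 40 °C
Reagents that add atoms: none
Why: Cross-metathesis of a terminal alkene with an enal partner gives the conjugated aldehyde as the thermodynamically favoured E isomer. This secures the alkene geometry that step 15 turns into the C5 configuration.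

Step 12
Reactants: 19 methyl 2-[3,5-bis(benzyloxy)phenoxy]-4-[(1R,4S)-2,2-dimethyl-4-{2-[(3E)-5-oxopent-3-en-1-yl]-1,3-dioxolan-2-yl}cyclobutyl]butanoate
Product: 20 methyl 2-[3,5-bis(benzyloxy)phenoxy]-4-[(1R,4S)-4-{2-[(3E)-5-hydroxypent-3-en-1-yl]-1,3-dioxolan-2-yl}-2,2-dimethylcyclobutyl]butanoate
Conditions: NaBH4, CeCl3·7H2O, MeOH, −40 °C
Reagents that add atoms: none
Why: Luche 1,2-reduction of the enal, selective over the methyl ester and harmless to the ketal, gives the E-allylic alcohol.

Step 13
Reactants: 20 methyl 2-[3,5-bis(benzyloxy)phenoxy]-4-[(1R,4S)-4-{2-[(3E)-5-hydroxypent-3-en-1-yl]-1,3-dioxolan-2-yl}-2,2-dimethylcyclobutyl]butanoate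
Product: 21 2-[3,5-bis(benzyloxy)phenoxy]-4-[(1R,4S)-4-{2-[(3E)-5-hydroxypent-3-en-1-yl]-1,3-dioxolan-2-yl}-2,2-dimethylcyclobutyl]butanoic acid
Conditions: LiOH·H2O, THF/MeOH/H2O, rt; then dilute HCl to pH 4, 0 °C
Reagents that add atoms: lithium hydroxide, [Li+].[OH-]
Why: Saponification of the activated α-aryloxy methyl ester; the mild acidification keeps the dioxolane.

Step 14
Reactants: 21 2-[3,5-bis(benzyloxy)phenoxy]-4-[(1R,4S)-4-{2-[(3E)-5-hydroxypent-3-en-1-yl]-1,3-dioxolan-2-yl}-2,2-dimethylcyclobutyl]butanoic acid
Product: 23 thirteen-membered E-allylic lactone of 21: ring C12(=O)–O–CH2–C1′H=C5H–C6–C7–C8–C9–C1–C2–C3–C4 with 3,5-bis(benzyloxy)phenoxy on C4 (both epimers), spiro-1,3-dioxolane at C8 and the trans-fused 11,11-dimethylcyclobutane (1R,9S), via mixed anhydride 22 (not isolated)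
Conditions: 2,4,6-Cl3C6H2COCl, Et3N, THF, rt; then slow addition to DMAP, toluene, 80 °C (1 mM)
Reagents that add atoms: none
Why: Yamaguchi macrolactonisation: under high dilution the primary allylic hydroxyl acylates the mixed anhydride and closes an unstrained thirteen-membered ring. The alkene geometry and C1/C9 are not touched.

Step 15
Reactants: 23 thirteen-membered E-allylic α-aryloxy lactone
Product: 26 (1R,4R,5S,9S)-4-[3,5-bis(benzyloxy)phenoxy]-5-ethenyl-8,8-(ethylenedioxy)-11,11-dimethylbicyclo[7.2.0]undecane-4-carboxylic acid (caryophyllane numbering), via silyl ketene acetal 24 (not isolated), via trimethylsilyl ester 25 (not isolated)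
Conditions: LiN(i-Pr)2, THF, −78 °C; Me3SiCl/Et3N, −78 °C → rt, then 60 °C; aqueous work-up at pH 4
Reagents that add atoms: none
Why: Deprotonation at C4 in THF gives a lithium enolate bridged between the enolate and aryloxy oxygens, so silylation fixes ketene acetal 24 with the aryloxy group cis to OSiMe3 and the C3 arm cis to the ring oxygen. On warming, 24 undergoes a concerted suprafacial [3,3] shift (Ireland–Claisen rearrangement) in which C4 bonds to C5 as the allylic C–O bond breaks; the closest known reaction type is the ester-enolate Claisen contraction of allylic macrolactones to 2-vinylcycloalkanecarboxylic acids. The nine-membered carbocycle is closed not end to end but through a six-membered chair-like transition state inside the thirteen-membered ring, the O–CH2–CH= unit being extruded as the vinyl group. C5 is set by the E alkene, which puts the C6 arm pseudo-equatorial. C4 is set relative to C5 by the ketene acetal geometry, which puts the aryloxy group pseudo-equatorial and the C3 arm pseudo-axial, so that carboxyl and vinyl end up cis on the carbocycle and the aryloxy and vinyl groups on opposite faces, as the trans-fused chroman requires. The absolute sense of the pair (4R,5S and not 4S,5R) is not fixed by the pericyclic array itself and must come from the conformation that the trans-fused gem-dimethylcyclobutane at C1/C9 imposes on 23. The selectivities needed are therefore the chelated enolate geometry (THF without polar additives, silylation at −78 °C), chair over boat, and the facial choice; the C4 epimers of 23 converge because C4 becomes trigonal. Hydrolysis of 25 on work-up gives 26.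

Step 16
Reactants: 26 nine-membered aryloxy acid
Product: 27 [(1R,4R,5S,9S)-4-[3,5-bis(benzyloxy)phenoxy]-5-ethenyl-8,8-(ethylenedioxy)-11,11-dimethylbicyclo[7.2.0]undecan-4-yl]methanol (caryophyllane numbering)
Conditions: LiAlH4, THF, 0 → 50 °C
Reagents that add atoms: none
Why: Hydride reduction of the carboxylic acid to the primary alcohol; the ketal, the benzyl ethers and the vinyl group are inert.

Step 17
Reactants: 27 C12 primary alcohol
Product: 28 methanesulfonate of 27
Conditions: MsCl, Et3N, CH2Cl2, 0 °C
Reagents that add atoms: methanesulfonyl chloride, CS(=O)(=O)Cl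
Why: Sulfonylation of the primary alcohol prepares C12 for hydride displacement.

Step 18
Reactants: 28 C12 methanesulfonate
Product: 29 (1R,4R,5S,9S)-4-[3,5-bis(benzyloxy)phenoxy]-5-ethenyl-8,8-(ethylenedioxy)-4,11,11-trimethylbicyclo[7.2.0]undecane (caryophyllane numbering)
Conditions: LiBHEt3, THF, 0 → 65 °C
Reagents that add atoms: none
Why: SN2 displacement of a primary sulfonate by the strongly nucleophilic triethylborohydride turns C12 into the methyl group. The reaction type is established for neopentyl-type sulfonates and for sulfonyloxymethyl groups on aryloxy-bearing quaternary carbons.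

Step 19
Reactants: 29 C12-methyl vinyl compound
Product: 31 (1R,4R,5R,9S)-4-[3,5-bis(benzyloxy)phenoxy]-8,8-(ethylenedioxy)-4,11,11-trimethylbicyclo[7.2.0]undecane-5-carbaldehyde (caryophyllane numbering; same spatial arrangement at C5 as in 29), via vicinal diol 30 (not isolated)
Conditions: OsO4 (2 mol %), NaIO4, 2,6-lutidine, 1,4-dioxane/H2O, rt
Reagents that add atoms: osmium tetroxide, O=[Os](=O)(=O)=O; sodium periodate, [Na+].[O-][I](=O)(=O)=O
Why: Lemieux–Johnson cleavage (dihydroxylation, then periodate cleavage of the diol) removes the terminal carbon and leaves C1′ as an aldehyde. It is preferred to ozone because the trialkoxyarene is itself ozone-sensitive, and the buffered medium protects the epimerisable C5.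

Step 20
Reactants: 31 C1′ aldehyde; 32 phenylmagnesium bromide
Product: 33 [(1R,4R,5S,9S)-4-[3,5-bis(benzyloxy)phenoxy]-8,8-(ethylenedioxy)-4,11,11-trimethylbicyclo[7.2.0]undecan-5-yl](phenyl)methanol (both carbinol epimers)
Conditions: 32, THF, −78 → −20 °C; aq. NH4Cl
Reagents that add atoms: none
Why: Grignard addition to the aldehyde attaches the phenyl group to C1′. The carbinol configuration is irrelevant because C1′ is ionised in the next step.

Step 21
Reactants: 33 benzylic carbinol
Product: 35 5,7-bis(benzyloxy)chroman with C8 ketone (1R,4R,5S,9S,1′R), the bis(benzyl) ether of the C8-oxo analogue of the target skeleton, via chroman ketal 34 (not isolated)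
Conditions: CF3CO2H, CH2Cl2, −20 → 0 °C; then THF/1 M aq. HCl, rt
Reagents that add atoms: water, O
Why: Acid ionises the benzylic alcohol and the cation is captured by the ortho carbon of the trialkoxyarene (intramolecular Friedel–Crafts alkylation closing the six-membered ring; both ortho positions are equivalent). In the chair-like closure the phenyl group lies pseudo-equatorial, away from the axial C12 methyl, which gives 1′R. Aqueous acid then hydrolyses the dioxolane to the C8 ketone.

Step 22
Reactants: 35 bis(benzyloxy)chroman ketone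
Product: 36 5,7-dihydroxychroman with C8 ketone (1R,4R,5S,9S,1′R)
Conditions: H2 (1 atm), 10% Pd/C, EtOAc/MeOH, rt
Reagents that add atoms: none
Why: Hydrogenolysis of the two aryl benzyl ethers under neutral conditions. No alkene is present at this stage, and the ketone, the tertiary aryl ether and the diarylmethine survive.

Step 23
Reactants: 36 dihydroxychroman ketone
Product: 37 5,7-dihydroxychroman with C8 exocyclic methylene (1R,4R,5S,9S,1′R)
Conditions: Ph3PCH3Br, KOt-Bu (excess), THF, 0 → 50 °C
Reagents that add atoms: methyltriphenylphosphonium bromide, C[P+](c1ccccc1)(c1ccccc1)c1ccccc1.[Br-]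
Why: Wittig methylenation of the C8 ketone with excess ylide, the phenols being carried as phenoxides. C9 is α to the ketone, but the trans ring fusion is the more stable arrangement of this 4/9 system, so the basic medium should not erode it.

Step 24
Reactants: 37 dihydroxychroman with C8 methylene
Product: 39 CNP0253700.4 (target), via bis(iminium) salt 38 (not isolated)
Conditions: [Me2N=CHCl]Cl (3 equiv), MeCN/DMF, 0 °C → rt; then aq. NaOAc, rt
Reagents that add atoms: (chloromethylene)dimethyliminium chloride, C[N+](C)=CCl.[Cl-]; water, O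
Why: Vilsmeier–Haack formylation: the phloroglucinol-type ring, activated by three oxygen substituents, is substituted at both free positions by the chloroiminium ion, and hydrolysis of the bis(iminium) salt gives the two aldehydes. The isolated 1,1-disubstituted alkene is far less nucleophilic than the arene.

## Compound list

1 | (S)-4-(tert-butyldimethylsilyloxy)cyclopent-2-enone | O=C1C=C[C@@H](O[Si](C)(C)C(C)(C)C)C1 | starting material
2 | isobutene | C=C(C)C | starting material
3 | (1R,4S,5R)-4-(tert-butyldimethylsilyloxy)-6,6-dimethylbicyclo[3.2.0]heptan-2-one | O=C1C[C@H](O[Si](C)(C)C(C)(C)C)[C@@H]2[C@H]1CC2(C)C | intermediate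
4 | (1R,5R)-6,6-dimethylbicyclo[3.2.0]hept-3-en-2-one | O=C1C=C[C@@H]2[C@H]1CC2(C)C | intermediate
5 | triethyl{[(1R,5R)-6,6-dimethylbicyclo[3.2.0]hept-2-en-2-yl]oxy}silane | CC[Si](CC)(CC)OC1=CC[C@@H]2[C@H]1CC2(C)C | intermediate
6 | triethylsilyl (1R,2R)-3,3-dimethyl-2-(2-oxoethyl)cyclobutane-1-carboxylate | O=CC[C@@H]1[C@H](C(=O)O[Si](CC)(CC)CC)CC1(C)C | intermediate
7 | (1R,2R)-3,3-dimethyl-2-(2-oxoethyl)cyclobutane-1-carboxylic acid | O=CC[C@@H]1[C@H](C(=O)O)CC1(C)C | intermediate
8 | 3,5-bis(benzyloxy)phenol | Oc1cc(OCc2ccccc2)cc(OCc2ccccc2)c1 | starting material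
9 | methyl 2-diazo-2-(dimethoxyphosphoryl)acetate | COC(=O)C(=[N+]=[N-])P(=O)(OC)OC | starting material
10 | methyl 2-[3,5-bis(benzyloxy)phenoxy]-2-(dimethoxyphosphoryl)acetate | COC(=O)C(Oc1cc(OCc2ccccc2)cc(OCc2ccccc2)c1)P(=O)(OC)OC | intermediate
11 | (1R,2R)-2-{3-[3,5-bis(benzyloxy)phenoxy]-4-methoxy-4-oxobut-2-en-1-yl}-3,3-dimethylcyclobutane-1-carboxylic acid | COC(=O)C(Oc3cc(OCc4ccccc4)cc(OCc4ccccc4)c3)=CC[C@@H]1[C@H](C(=O)O)CC1(C)C | intermediate
12 | (1R,2R)-2-{3-[3,5-bis(benzyloxy)phenoxy]-4-methoxy-4-oxobutyl}-3,3-dimethylcyclobutane-1-carboxylic acid | COC(=O)C(Oc3cc(OCc4ccccc4)cc(OCc4ccccc4)c3)CC[C@@H]1[C@H](C(=O)O)CC1(C)C | intermediate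
13 | but-3-en-1-ylzinc bromide | C=CCC[Zn]Br | starting material
14 | methyl 2-[3,5-bis(benzyloxy)phenoxy]-4-[(1R,4R)-4-(chlorocarbonyl)-2,2-dimethylcyclobutyl]butanoate | COC(=O)C(Oc3cc(OCc4ccccc4)cc(OCc4ccccc4)c3)CC[C@@H]1[C@H](C(Cl)=O)CC1(C)C | intermediate
15 | methyl 2-[3,5-bis(benzyloxy)phenoxy]-4-[(1R,4R)-2,2-dimethyl-4-(pent-4-enoyl)cyclobutyl]butanoate | COC(=O)C(Oc3cc(OCc4ccccc4)cc(OCc4ccccc4)c3)CC[C@@H]1[C@H](C(=O)CCC=C)CC1(C)C | intermediate
16 | methyl 2-[3,5-bis(benzyloxy)phenoxy]-4-[(1R,4S)-2,2-dimethyl-4-(pent-4-enoyl)cyclobutyl]butanoate | COC(=O)C(Oc3cc(OCc4ccccc4)cc(OCc4ccccc4)c3)CC[C@@H]1[C@@H](C(=O)CCC=C)CC1(C)C | intermediate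
17 | methyl 2-[3,5-bis(benzyloxy)phenoxy]-4-{(1R,4S)-4-[2-(but-3-en-1-yl)-1,3-dioxolan-2-yl]-2,2-dimethylcyclobutyl}butanoate | COC(=O)C(Oc3cc(OCc4ccccc4)cc(OCc4ccccc4)c3)CC[C@@H]1[C@@H](C2(CCC=C)OCCO2)CC1(C)C | intermediate
18 | (E)-but-2-enal | C/C=C/C=O | starting material
19 | methyl 2-[3,5-bis(benzyloxy)phenoxy]-4-[(1R,4S)-2,2-dimethyl-4-{2-[(3E)-5-oxopent-3-en-1-yl]-1,3-dioxolan-2-yl}cyclobutyl]butanoate | COC(=O)C(Oc3cc(OCc4ccccc4)cc(OCc4ccccc4)c3)CC[C@@H]1[C@@H](C2(CC/C=C/C=O)OCCO2)CC1(C)C | intermediate
20 | methyl 2-[3,5-bis(benzyloxy)phenoxy]-4-[(1R,4S)-4-{2-[(3E)-5-hydroxypent-3-en-1-yl]-1,3-dioxolan-2-yl}-2,2-dimethylcyclobutyl]butanoate | COC(=O)C(Oc3cc(OCc4ccccc4)cc(OCc4ccccc4)c3)CC[C@@H]1[C@@H](C2(CC/C=C/CO)OCCO2)CC1(C)C | intermediate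
21 | 2-[3,5-bis(benzyloxy)phenoxy]-4-[(1R,4S)-4-{2-[(3E)-5-hydroxypent-3-en-1-yl]-1,3-dioxolan-2-yl}-2,2-dimethylcyclobutyl]butanoic acid | OC(=O)C(Oc3cc(OCc4ccccc4)cc(OCc4ccccc4)c3)CC[C@@H]1[C@@H](C2(CC/C=C/CO)OCCO2)CC1(C)C | intermediate
22 | mixed anhydride of 21 with 2,4,6-trichlorobenzoic acid | O=C(OC(=O)c5c(Cl)cc(Cl)cc5Cl)C(Oc3cc(OCc4ccccc4)cc(OCc4ccccc4)c3)CC[C@@H]1[C@@H](C2(CC/C=C/CO)OCCO2)CC1(C)C | intermediate
23 | thirteen-membered E-allylic α-[3,5-bis(benzyloxy)phenoxy] lactone with C8 dioxolane and (1R,9S) trans-cyclobutane (C4 epimers) | O=C1OC/C=C/CCC3(OCCO3)[C@H]2CC(C)(C)[C@@H]2CCC1Oc1cc(OCc4ccccc4)cc(OCc4ccccc4)c1 | intermediate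
24 | O-trimethylsilyl ketene acetal of 23 (aryloxy cis to OSiMe3) | O1C/C=C/CCC2(OCCO2)[C@H]3CC(C)(C)[C@@H]3CC/C(Oc4cc(OCc5ccccc5)cc(OCc5ccccc5)c4)=C1/O[Si](C)(C)C | intermediate
25 | trimethylsilyl ester of 26 | C12(OCCO1)CC[C@@H](C=C)[C@@](Oc3cc(OCc4ccccc4)cc(OCc4ccccc4)c3)(C(=O)O[Si](C)(C)C)CC[C@@H]1[C@@H]2CC1(C)C | intermediate
26 | (1R,4R,5S,9S)-4-[3,5-bis(benzyloxy)phenoxy]-5-ethenyl-8,8-(ethylenedioxy)-11,11-dimethylbicyclo[7.2.0]undecane-4-carboxylic acid | C12(OCCO1)CC[C@@H](C=C)[C@@](Oc3cc(OCc4ccccc4)cc(OCc4ccccc4)c3)(C(=O)O)CC[C@@H]1[C@@H]2CC1(C)C | intermediate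
27 | [(1R,4R,5S,9S)-4-[3,5-bis(benzyloxy)phenoxy]-5-ethenyl-8,8-(ethylenedioxy)-11,11-dimethylbicyclo[7.2.0]undecan-4-yl]methanol | C12(OCCO1)CC[C@@H](C=C)[C@@](Oc3cc(OCc4ccccc4)cc(OCc4ccccc4)c3)(CO)CC[C@@H]1[C@@H]2CC1(C)C | intermediate
28 | methanesulfonate of 27 | C12(OCCO1)CC[C@@H](C=C)[C@@](Oc3cc(OCc4ccccc4)cc(OCc4ccccc4)c3)(COS(C)(=O)=O)CC[C@@H]1[C@@H]2CC1(C)C | intermediate
29 | (1R,4R,5S,9S)-4-[3,5-bis(benzyloxy)phenoxy]-5-ethenyl-8,8-(ethylenedioxy)-4,11,11-trimethylbicyclo[7.2.0]undecane | C12(OCCO1)CC[C@@H](C=C)[C@@](Oc3cc(OCc4ccccc4)cc(OCc4ccccc4)c3)(C)CC[C@@H]1[C@@H]2CC1(C)C | intermediate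
30 | vicinal diol from dihydroxylation of the vinyl group of 29 | C12(OCCO1)CC[C@@H](C(O)CO)[C@@](Oc3cc(OCc4ccccc4)cc(OCc4ccccc4)c3)(C)CC[C@@H]1[C@@H]2CC1(C)C | intermediate
31 | (1R,4R,5R,9S)-4-[3,5-bis(benzyloxy)phenoxy]-8,8-(ethylenedioxy)-4,11,11-trimethylbicyclo[7.2.0]undecane-5-carbaldehyde | C12(OCCO1)CC[C@@H](C=O)[C@@](Oc3cc(OCc4ccccc4)cc(OCc4ccccc4)c3)(C)CC[C@@H]1[C@@H]2CC1(C)C | intermediate
32 | phenylmagnesium bromide | Br[Mg]c1ccccc1 | starting material
33 | [(1R,4R,5S,9S)-4-[3,5-bis(benzyloxy)phenoxy]-8,8-(ethylenedioxy)-4,11,11-trimethylbicyclo[7.2.0]undecan-5-yl](phenyl)methanol | C12(OCCO1)CC[C@@H](C(O)c5ccccc5)[C@@](Oc3cc(OCc4ccccc4)cc(OCc4ccccc4)c3)(C)CC[C@@H]1[C@@H]2CC1(C)C | intermediate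
34 | 5,7-bis(benzyloxy)-4-phenylchroman fused to the caryophyllane ring, C8 dioxolane (1R,4R,5S,9S,1′R) | C15(OCCO5)CC[C@H]2[C@H](c3ccccc3)c3c(OCc4ccccc4)cc(OCc4ccccc4)cc3O[C@]2(C)CC[C@@H]2[C@@H]1CC2(C)C | intermediate
35 | 5,7-bis(benzyloxy)chroman with C8 ketone (1R,4R,5S,9S,1′R) | O=C1CC[C@H]2[C@H](c3ccccc3)c3c(OCc4ccccc4)cc(OCc4ccccc4)cc3O[C@]2(C)CC[C@@H]2[C@@H]1CC2(C)C | intermediate
36 | 5,7-dihydroxychroman with C8 ketone | O=C1CC[C@H]2[C@H](c3ccccc3)c3c(O)cc(O)cc3O[C@]2(C)CC[C@@H]2[C@@H]1CC2(C)C | intermediate
37 | 5,7-dihydroxychroman with C8 methylene | C=C1CC[C@H]2[C@H](c3ccccc3)c3c(O)cc(O)cc3O[C@]2(C)CC[C@@H]2[C@@H]1CC2(C)C | intermediate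
38 | 6,8-bis[(dimethyliminio)methyl] dichloride of 37 | C=C1CC[C@H]2[C@H](c3ccccc3)c3c(O)c(C=[N+](C)C)c(O)c(C=[N+](C)C)c3O[C@]2(C)CC[C@@H]2[C@@H]1CC2(C)C.[Cl-].[Cl-] | intermediate
39 | CNP0253700.4 | C=C1CC[C@H]2[C@H](c3ccccc3)c3c(O)c(C=O)c(O)c(C=O)c3O[C@]2(C)CC[C@@H]2[C@@H]1CC2(C)C | target

## Step count and least certain steps

Total: 24 steps. Longest linear sequence: 23 steps (steps 1–4 and 6–24); step 5 is a one-step side branch.

**Step 15 (key step).** The most likely failure is poor discrimination between the two diastereomeric chair arrays (or leakage through a boat). The centres that must bias the ring, C1 and C9, are far from the reacting termini, and a nine-membered product is at the small end of what this contraction delivers.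
Fallback (sets out from 17, returns at 31): the facial choice is handed to a carbinol stereocentre on the allylic carbon, which the later alkene cleavage removes again.
- Cross-metathesis of 17 with but-3-en-2-one gives the E-enone F1.
- Corey–Bakshi–Shibata reduction with the (S)-oxazaborolidine gives the (R)-allylic alcohol F2, and saponification gives the hydroxy acid F3.
- Yamaguchi activation to the mixed anhydride F4 and lactonisation give the methyl-substituted thirteen-membered lactone F5.
- Enolisation and silylation as in step 15 give the silyl ketene acetal F6. Its chair with the carbinol methyl pseudo-equatorial can use only one alkene face and leads, through the silyl ester F7, to the (E)-propenyl acid F8 with the 4R,5S configuration.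
- The operations of steps 16–18 give the alcohol F9, the mesylate F10 and the C12-methyl propenyl compound F11.
- The conditions of step 19 cleave the propenyl group of F11 to 31.

**Step 1.** The likely failures are incomplete facial selectivity and formation of the head-to-head regioisomer. The silyloxy group is one atom away from the nearer reacting carbon, and isobutene is only weakly polarised.
Fallback (sets out from 2, returns at 5): cyclopent-2-enone F12 and 2 are combined in an enantioselective [2+2] photocycloaddition under a chiral oxazaborolidine–AlBr3 Lewis acid, which gives the saturated ketone (1R,5R)-6,6-dimethylbicyclo[3.2.0]heptan-2-one F13 directly. Kinetic enolisation away from the ring fusion (LiN(i-Pr)2, Et3SiCl, THF, −78 °C) then gives 5.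

**Step 14.** Intermolecular esterification to diolides may outrun ring closure, because the seco acid has to fold a trans-cyclobutane and an E alkene into one ring.
Fallback (sets out from 17, returns at 23): the ring is closed at the alkene instead of the ester. Saponification of 17 gives the acid F14, carbodiimide esterification with prop-2-en-1-ol gives the allyl ester F15, and ring-closing metathesis with second-generation Grubbs catalyst at high dilution gives 23 after removal of any Z isomer.

**Step 18.** Hydride displacement at the neopentyl-type C12 may be slow. Attack at sulfur would return 27, and the electron-rich aryloxy ring could cyclise onto C12.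
Fallback (sets out from 27, returns at 29): a radical replaces the SN2 step. Acylation of 27 with phenyl chlorothionoformate gives the O-phenyl thionocarbonate F16, and Barton–McCombie deoxygenation (Bu3SnH, AIBN, toluene, 110 °C) gives 29.

**Step 24.** The chloroiminium ion or the hydrogen chloride set free may attack the C8 methylene, or the reaction may stop after one formylation because the first iminium group deactivates the ring.
Fallback (sets out from 35, returns at 39): the formyl carbons are introduced through aryl–lithium chemistry.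
- Bromination of 35 with N-bromosuccinimide (2 equiv) gives the 6,8-dibromide F17.
- Wittig methylenation gives the dibromo alkene F18.
- Bromine–lithium exchange with t-BuLi and quenching with DMF give the dialdehyde bis(benzyl) ether F19.
- BCl3 with pentamethylbenzene at −78 °C removes the benzyl groups, assisted by chelation to the ortho formyl groups, and gives 39.

## Further compounds

F1 | step 15 | E-enone from cross-metathesis of 17 with but-3-en-2-one | COC(=O)C(Oc3cc(OCc4ccccc4)cc(OCc4ccccc4)c3)CC[C@@H]1[C@@H](C2(CC/C=C/C(C)=O)OCCO2)CC1(C)C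
F2 | step 15 | (R)-allylic alcohol methyl ester | COC(=O)C(Oc3cc(OCc4ccccc4)cc(OCc4ccccc4)c3)CC[C@@H]1[C@@H](C2(CC/C=C/[C@@H](C)O)OCCO2)CC1(C)C
F3 | step 15 | (R)-hydroxy acid | OC(=O)C(Oc3cc(OCc4ccccc4)cc(OCc4ccccc4)c3)CC[C@@H]1[C@@H](C2(CC/C=C/[C@@H](C)O)OCCO2)CC1(C)C
F4 | step 15 | mixed anhydride of F3 with 2,4,6-trichlorobenzoic acid | O=C(OC(=O)c5c(Cl)cc(Cl)cc5Cl)C(Oc3cc(OCc4ccccc4)cc(OCc4ccccc4)c3)CC[C@@H]1[C@@H](C2(CC/C=C/[C@@H](C)O)OCCO2)CC1(C)C
F5 | step 15 | thirteen-membered lactone with (R)-methyl carbinol carbon | O=C1O[C@H](C)/C=C/CCC3(OCCO3)[C@H]2CC(C)(C)[C@@H]2CCC1Oc1cc(OCc4ccccc4)cc(OCc4ccccc4)c1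
F6 | step 15 | silyl ketene acetal of F5 | O1[C@H](C)/C=C/CCC2(OCCO2)[C@H]3CC(C)(C)[C@@H]3CC/C(Oc4cc(OCc5ccccc5)cc(OCc5ccccc5)c4)=C1/O[Si](C)(C)C
F7 | step 15 | trimethylsilyl ester of F8 | C12(OCCO1)CC[C@@H](/C=C/C)[C@@](Oc3cc(OCc4ccccc4)cc(OCc4ccccc4)c3)(C(=O)O[Si](C)(C)C)CC[C@@H]1[C@@H]2CC1(C)C
F8 | step 15 | (E)-propenyl analogue of 26 | C12(OCCO1)CC[C@@H](/C=C/C)[C@@](Oc3cc(OCc4ccccc4)cc(OCc4ccccc4)c3)(C(=O)O)CC[C@@H]1[C@@H]2CC1(C)C
F9 | step 15 | (E)-propenyl analogue of 27 | C12(OCCO1)CC[C@@H](/C=C/C)[C@@](Oc3cc(OCc4ccccc4)cc(OCc4ccccc4)c3)(CO)CC[C@@H]1[C@@H]2CC1(C)C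
F10 | step 15 | (E)-propenyl analogue of 28 | C12(OCCO1)CC[C@@H](/C=C/C)[C@@](Oc3cc(OCc4ccccc4)cc(OCc4ccccc4)c3)(COS(C)(=O)=O)CC[C@@H]1[C@@H]2CC1(C)C
F11 | step 15 | (E)-propenyl analogue of 29 | C12(OCCO1)CC[C@@H](/C=C/C)[C@@](Oc3cc(OCc4ccccc4)cc(OCc4ccccc4)c3)(C)CC[C@@H]1[C@@H]2CC1(C)C
F12 | step 1 | cyclopent-2-enone | O=C1C=CCC1
F13 | step 1 | (1R,5R)-6,6-dimethylbicyclo[3.2.0]heptan-2-one | O=C1CC[C@@H]2[C@H]1CC2(C)C
F14 | step 14 | acid from saponification of 17 | OC(=O)C(Oc3cc(OCc4ccccc4)cc(OCc4ccccc4)c3)CC[C@@H]1[C@@H](C2(CCC=C)OCCO2)CC1(C)C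
F15 | step 14 | allyl ester of F14 | C=CCOC(=O)C(Oc3cc(OCc4ccccc4)cc(OCc4ccccc4)c3)CC[C@@H]1[C@@H](C2(CCC=C)OCCO2)CC1(C)C
F16 | step 18 | O-phenyl thionocarbonate of 27 | C12(OCCO1)CC[C@@H](C=C)[C@@](Oc3cc(OCc4ccccc4)cc(OCc4ccccc4)c3)(COC(=S)Oc5ccccc5)CC[C@@H]1[C@@H]2CC1(C)C
F17 | step 24 | 6,8-dibromide of 35 | O=C1CC[C@H]2[C@H](c3ccccc3)c3c(OCc4ccccc4)c(Br)c(OCc4ccccc4)c(Br)c3O[C@]2(C)CC[C@@H]2[C@@H]1CC2(C)C
F18 | step 24 | 6,8-dibromo bis(benzyl) ether with C8 methylene | C=C1CC[C@H]2[C@H](c3ccccc3)c3c(OCc4ccccc4)c(Br)c(OCc4ccccc4)c(Br)c3O[C@]2(C)CC[C@@H]2[C@@H]1CC2(C)C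
F19 | step 24 | bis(benzyl) ether of 39 | C=C1CC[C@H]2[C@H](c3ccccc3)c3c(OCc4ccccc4)c(C=O)c(OCc4ccccc4)c(C=O)c3O[C@]2(C)CC[C@@H]2[C@@H]1CC2(C)C
A1 | alternative 1 | enyne: 5,7-dimethoxy-4-phenylchroman with a 4-methylpent-3-enyl chain on C4 and a 3-(tert-butyldimethylsilyloxy)pent-4-ynyl chain on C5 | CC(C)(C)[Si](C)(C)O[C@@H](C#C)CC[C@H]2[C@H](c3ccccc3)c3c(OC)cc(OC)cc3O[C@]2(C)CCC=C(C)C
A2 | alternative 1 | cyclobutene-fused nine-membered ring with C8 silyl ether | CC(C)(C)[Si](C)(C)O[C@@H]1CC[C@H]2[C@H](c3ccccc3)c3c(OC)cc(OC)cc3O[C@]2(C)CC[C@@H]2C1=CC2(C)C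
A3 | alternative 2 | diene: 2-methyl-2-vinylchroman tethered to the trans-2-vinyl-3,3-dimethylcyclobutyl ketone | C=C[C@@H]1[C@@H](C(=O)CC[C@H]2[C@H](c3ccccc3)c3c(OC)cc(OC)cc3O[C@]2(C)C=C)CC1(C)C
A4 | alternative 2 | Z-cyclononene with C8 ketone | O=C1CC[C@H]2[C@H](c3ccccc3)c3c(OC)cc(OC)cc3O[C@]2(C)/C=C\[C@@H]2[C@@H]1CC2(C)C
A5 | alternative 3 | chroman-fused Z-cyclononenone (C8 ketone, C1=C9) | O=C1CC[C@H]2[C@H](c3ccccc3)c3c(OC)cc(OC)cc3O[C@]2(C)CC/C=C\1
A6 | alternative 3 | C8 ketone with trans-fused gem-dimethylcyclobutane | O=C1CC[C@H]2[C@H](c3ccccc3)c3c(OC)cc(OC)cc3O[C@]2(C)CC[C@@H]2[C@@H]1CC2(C)C
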